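**Target:** Waltherione H is (5S,8R)-1,3,8-trimethoxy-2-methyl-5-(5-phenylpentyl)-5,6,7,8-tetrahydroquinolin-4(1H)-one. From the SMILES, the 5-chain and the 8-OMe are cis.

**Assumptions**
- (R)-5-Oxotetrahydrofuran-2-carboxylic acid (from D-glutamic acid) and 3-methoxypentane-2,4-dione are treated as purchasable building blocks.
- The cis relationship, rather than trans, is the one in the given SMILES and is assumed to be reachable in the cyclisation.

## Retrosynthetic overview
1. The C4a–C5 bond comes from a photoredox reductive 6-exo aryl-radical cyclisation of a 5-iodo-N-methoxy-4-pyridone onto a tethered Z-alkene. C5 is set by 1,4-induction from the C8-OMe centre.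
2. The iodopyridone comes from the pyridone, then the pyranone, then a 1,3,5-triketone. The triketone is made from an α-methoxy ester plus the dianion of 3-methoxypentane-2,4-dione.
3. The α-methoxy ester comes from a D-glutamate-derived lactone acid by lactol formation, Wittig olefination and methylation. The lactone acid supplies the C8 stereocentre and the C8a–C5 carbon chain.
4. Rings are formed in the order pyranone, then pyridone (by O/N-OMe exchange), then the carbocycle.

## Route

**Step 1**
Reactants: 1, (2R)-5-oxooxolane-2-carboxylic acid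
Product: 2, (2R)-5-hydroxyoxolane-2-carboxylic acid (lactol, anomeric mixture)
Conditions: DIBAL-H (3.2 equiv), THF, −78 °C, 3 h; Rochelle salt work-up
Reagents that add atoms: none
Why: DIBAL-H reduces the lactone carbonyl to the lactol, while the acid is protected as its aluminium carboxylate. The C–O stereocentre (future C8, R) is untouched.

**Step 2**
Reactants: 2; 3, (5-phenylpentyl)triphenylphosphonium bromide
Product: 4, (2R,5Z)-2-hydroxy-10-phenyldec-5-enoic acid
Conditions: 3 (3.5 equiv), KOtBu (8 equiv), THF, 0 → 25 °C, 14 h
Reagents that add atoms: 3, [Br-].[P+](CCCCCc1ccccc1)(c1ccccc1)(c1ccccc1)c1ccccc1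
Why: Wittig olefination of the open-chain aldehyde form of the lactol with a non-stabilised ylide gives the Z-alkene and installs the full 5-phenylpentyl-bearing chain. No stereocentre is changed.

**Step 3**
Reactants: 4; 5, iodomethane
Product: 6, methyl (2R,5Z)-2-methoxy-10-phenyldec-5-enoate
Conditions: MeI (12 equiv), Ag2O (5 equiv), DMF, 25 °C, 24 h, dark
Reagents that add atoms: 5, CI
Why: Purdie-type methylation (MeI/Ag2O) converts both the carboxylic acid and the α-hydroxy group, and is mild enough to avoid racemising the α-stereocentre.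

**Step 4**
Reactants: 6; 7, 3-methoxypentane-2,4-dione
Product: 8, (7R,10Z)-3,7-dimethoxy-15-phenylpentadec-10-ene-2,4,6-trione
Conditions: 7 (3 equiv), NaH (3 equiv) then n-BuLi (3 equiv), THF, 0 °C, 30 min; add 6, 0 → 25 °C, 4 h; aq. HCl
Reagents that add atoms: none
Why: Weiler/Harris-type Claisen acylation: the terminal carbanion of the symmetric dianion of 7 attacks the activated α-methoxy ester. The product stays as its enolate under the reaction conditions, so the C7 stereocentre is not epimerised.

**Step 5**
Reactants: 8
Product: 9, 2-[(1R,4Z)-1-methoxy-9-phenylnon-4-en-1-yl]-5-methoxy-6-methyl-4H-pyran-4-one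
Conditions: TFA (10 equiv), CH2Cl2, 25 °C, 6 h
Reagents that add atoms: none
Why: Acid-catalysed cyclodehydration of the 1,3,5-triketone to the 4-pyranone (the maltol-type 3-OMe/2-Me pattern forms here).

**Step 6**
Reactants: 9; 10, O-methylhydroxylamine hydrochloride
Product: 11, 1,3-dimethoxy-2-methyl-6-[(1R,4Z)-1-methoxy-9-phenylnon-4-en-1-yl]pyridin-4(1H)-one
Conditions: 10 (6 equiv), pyridine (8 equiv), EtOH, 80 °C, sealed tube, 24 h
Reagents that add atoms: 10, CON.Cl
Why: Pyranone-to-pyridone exchange by conjugate addition of the α-effect nucleophile MeONH2, ring opening, then recyclisation and dehydration, giving the N-methoxy-4-pyridone.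

**Step 7**
Reactants: 11; 12, N-iodosuccinimide
Product: 13, 5-iodo-1,3-dimethoxy-2-methyl-6-[(1R,4Z)-1-methoxy-9-phenylnon-4-en-1-yl]pyridin-4(1H)-one
Conditions: NIS (1.1 equiv), MeCN, 0 → 25 °C, 2 h, dark
Reagents that add atoms: 12, O=C1CCC(=O)N1I
Why: Electrophilic iodination at the only free, enaminone-type α-carbon of the pyridone (future C4a).

**Step 8**
Reactants: 13
Product: 14, Waltherione H, (5S,8R)-1,3,8-trimethoxy-2-methyl-5-(5-phenylpentyl)-5,6,7,8-tetrahydroquinolin-4(1H)-one
Conditions: fac-Ir(ppy)3 (2 mol %), iPr2NEt (3 equiv), Hantzsch ester (1.5 equiv), MeCN (0.01 M), blue LEDs (450 nm), 25 °C, 16 h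
Reagents that add atoms: none
Why: Proposed new method: photoredox single-electron reduction of the C–I bond of the α-iodo vinylogous amide gives a σ-type pyridon-3-yl radical. This radical adds 6-exo to the unactivated Z-alkene, and the resulting secondary alkyl radical abstracts H from the Hantzsch ester. This forms the C4a–C5 bond and the 5-phenylpentyl chain in one step. The closest known reaction is photoredox reductive aryl-radical hydroarylation (Beckwith-type 6-exo cyclisation), here applied to an N-alkoxy-4-pyridone radical. The C8 stereocentre controls C5: the pseudo-axial OMe (A(1,3) strain with N–OMe) directs the cyclisation to the cis-(5S,8R) isomer, and any minor trans isomer is removed by chromatography.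

## Compound list
1 | (2R)-5-oxooxolane-2-carboxylic acid | OC(=O)[C@H]1CCC(=O)O1 | starting material
2 | (2R)-5-hydroxyoxolane-2-carboxylic acid (lactol) | OC(=O)[C@H]1CCC(O)O1 | intermediate
3 | (5-phenylpentyl)triphenylphosphonium bromide | [Br-].[P+](CCCCCc1ccccc1)(c1ccccc1)(c1ccccc1)c1ccccc1 | starting material
4 | (2R,5Z)-2-hydroxy-10-phenyldec-5-enoic acid | OC(=O)[C@H](O)CC/C=C\CCCCc1ccccc1 | intermediate
5 | iodomethane | CI | starting material
6 | methyl (2R,5Z)-2-methoxy-10-phenyldec-5-enoate | COC(=O)[C@H](OC)CC/C=C\CCCCc1ccccc1 | intermediate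
7 | 3-methoxypentane-2,4-dione | CC(=O)C(OC)C(C)=O | starting material
8 | (7R,10Z)-3,7-dimethoxy-15-phenylpentadec-10-ene-2,4,6-trione | CC(=O)C(OC)C(=O)CC(=O)[C@H](OC)CC/C=C\CCCCc1ccccc1 | intermediate
9 | 2-[(1R,4Z)-1-methoxy-9-phenylnon-4-en-1-yl]-5-methoxy-6-methyl-4H-pyran-4-one | COc1c(C)oc([C@H](OC)CC/C=C\CCCCc2ccccc2)cc1=O | intermediate
10 | O-methylhydroxylamine hydrochloride | CON.Cl | starting material
11 | 1,3-dimethoxy-2-methyl-6-[(1R,4Z)-1-methoxy-9-phenylnon-4-en-1-yl]pyridin-4(1H)-one | COc1c(C)n(OC)c([C@H](OC)CC/C=C\CCCCc2ccccc2)cc1=O | intermediate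
12 | N-iodosuccinimide | O=C1CCC(=O)N1I | starting material
13 | 5-iodo-1,3-dimethoxy-2-methyl-6-[(1R,4Z)-1-methoxy-9-phenylnon-4-en-1-yl]pyridin-4(1H)-one | COc1c(C)n(OC)c([C@H](OC)CC/C=C\CCCCc2ccccc2)c(I)c1=O | intermediate
14 | Waltherione H | COc1c(C)n(OC)c2c(c1=O)[C@@H](CCCCCc1ccccc1)CC[C@H]2OC | target

## Totals
- Total step count: 8.
- Longest linear sequence: 8 steps (1 → 14).

## Three steps most likely to fail
1. **Step 8 (the proposed new step).** Problems could be poor cis/trans selectivity, direct hydrodeiodination, or 7-endo cyclisation.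
   - Fallback: close the ring by a two-electron route instead. Do a Pd-catalysed intramolecular Heck cyclisation of 13 (Pd(OAc)2, PPh3, Ag2CO3), then hydrogenate the resulting alkene from the face anti to the C8-OMe group. This is known chemistry.
2. **Step 6 (N-OMe pyridone formation).** MeONH2 is a weak nucleophile, so ring exchange could be low-yielding.
   - Fallback: treat 9 with NH2OH·HCl to give the 1-hydroxy-4-pyridone, then O-methylate it (MeI, K2CO3). This replaces the single exchange with stepwise N–OH formation and O-alkylation.
3. **Step 4 (Claisen acylation).** The α-methoxy ester has an acidic α-H, so there is a risk of epimerisation or of low chemoselectivity.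
   - Fallback: reduce 6 to the α-methoxy aldehyde (DIBAL-H). Add the dianion of 7 in an aldol reaction at −78 °C, then oxidise the aldol adduct with DMP to give triketone 8. This swaps the Claisen for an aldol/oxidation sequence.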